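## Retrosynthetic overview

1. Numbering: C1 (tertiary carbinol), C2 (OAc), C3 (OBz), C4=C5, C6 (C=O), C7 (exocyclic CH2). The strategy rests on C3 being an allylic carbinol bonded to the enone β-carbon C4, and on C3–C2–C1 with the branches C6 and C7 being a branched, apiose-type tetrose unit with a cis C1/C2 diol.
2. Target 18 ⇐ selective C2 acetylation ⇐ acetonide hydrolysis ⇐ C3 benzoylation of the bicyclic alcohol 15.
3. 15 ⇐ C3–C4 bond by intramolecular Nozaki–Hiyama–Kishi closure of the (Z)-β-iodoenone aldehyde 13. The cyclohexenone is the only ring that is built; the dioxolane is a protecting ring carried from the start.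
4. 13 ⇐ ozonolysis of a vinyl group (masked C3 aldehyde), hydroiodination of a C6 ynone and C7 benzoylation ⇐ ethynyl lactol 7 ⇐ ethynyl addition and glycol cleavage on the branched lactol 3.
5. 3 ⇐ formaldehyde aldol on diacetone-D-mannose 1. Mannose C2, C3, C1 and C4 become C1, C2, C6 and C3, and the new CH2OH becomes C7.

Key step: step 9

Assumption: centres that are destroyed later (the lactol carbons and the C6 carbinol) are carried as epimer mixtures and are left undefined in the SMILES. Positions are given in the target numbering above unless "mannose" is stated.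

## Route

Step 1
Reactants: 1 2,3:5,6-di-O-isopropylidene-α-D-mannofuranose; 2 formaldehyde
Product: 3 2-C-(hydroxymethyl)-2,3:5,6-di-O-isopropylidene-D-mannofuranose (anomer mixture; CH2OH trans to mannose C4 across the dioxolane)
Conditions: 37% aq. HCHO, K2CO3, MeOH, 65 °C
Reagents that add atoms: formaldehyde (2), C=O
Why: Crossed aldol of the open-chain aldehyde form of the lactol with formaldehyde under carbonate catalysis, a known reaction of 2,3-O-isopropylidene furanoses; the new quaternary centre (C1 of the target) is set by the substrate, because only the epimer with the formyl carbon cis to mannose C4 on the dioxolane can re-close to the cis-fused furanose, which also protects the aldehyde from Cannizzaro reduction.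

Step 2
Reactants: 3 2-C-(hydroxymethyl)-2,3:5,6-di-O-isopropylidene-D-mannofuranose; 4 ethynylmagnesium bromide
Product: 5 1-C-ethynyl-2-C-(hydroxymethyl)-2,3:5,6-di-O-isopropylidene-D-mannitol (acyclic triol; both C6 epimers)
Conditions: HC≡CMgBr (5 equiv), THF, 0 °C to rt
Reagents that add atoms: ethynylmagnesium bromide (4), C#C[Mg]Br
Why: Grignard addition to a lactol: after deprotonation of both hydroxyls the magnesium lactolate opens to the aldehyde, which takes up the small acetylide; the new C6 carbinol centre forms without control and is oxidised in step 6.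

Step 3
Reactants: 5 1-C-ethynyl-2-C-(hydroxymethyl)-2,3:5,6-di-O-isopropylidene-D-mannitol
Product: 7 ethynyl lactol (furanose ring O–C6H(C≡CH)–C1–C2–C3H(OH), cis-fused to the C1/C2 acetonide, free C7 hydroxymethyl on C1; epimers at C3 and C6), via pentol 6 (not isolated)
Conditions: H5IO6 (2.2 equiv), EtOAc, 0 °C to rt
Reagents that add atoms: none
Why: Periodic acid hydrolyses the terminal acetonide in preference to the internal one and cleaves the liberated 4,5,6-triol twice (Malaprade glycol cleavage), removing mannose C5 and C6; the resulting C3 aldehyde closes onto the cis-disposed C6 hydroxyl, the only one that can give a cis-fused lactol.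

Step 4
Reactants: 7 ethynyl lactol
Product: 8 enyne diol (2,2-dimethyl-1,3-dioxolane with vinyl on C2 and, on C1, CH2OH (C7) trans to the vinyl group and CH(OH)C≡CH (C6) cis to it)
Conditions: Ph3PCH3Br, KOtBu (4 equiv each), THF, 0 °C to rt
Reagents that add atoms: methyltriphenylphosphonium bromide, C[P+](c1ccccc1)(c1ccccc1)c1ccccc1.[Br-]
Why: Wittig methylenation of the open hydroxy-aldehyde form of a 2,3-O-isopropylidene furanose lactol, a standard ring-opening olefination; it masks C3 as a vinyl group and frees the C6 hydroxyl, with excess ylide covering the two hydroxyl protons.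

Step 5
Reactants: 8 enyne diol
Product: 9 C7 monobenzoate of 8 (free propargylic C6 hydroxyl)
Conditions: BzCl (1.05 equiv), pyridine, CH2Cl2, −30 to 0 °C
Reagents that add atoms: benzoyl chloride, O=C(Cl)c1ccccc1
Why: Kinetically selective acylation: the primary C7 hydroxyl reacts faster than the secondary propargylic C6 hydroxyl, which is flanked by the quaternary C1.

Step 6
Reactants: 9 C7 monobenzoate
Product: 10 ynone (C6 ketone bearing the ethynyl group, C7 benzoate, C3 as vinyl)
Conditions: Dess–Martin periodinane, CH2Cl2, 0 °C to rt
Reagents that add atoms: none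
Why: Dess–Martin oxidation of a secondary propargylic alcohol to the ynone under near-neutral conditions; C1 is quaternary, so the β-benzoyloxy ketone can neither eliminate nor epimerise.

Step 7
Reactants: 10 ynone
Product: 11 (Z)-β-iodoenone with C3 still as vinyl
Conditions: NaI, AcOH, rt, dark
Reagents that add atoms: sodium iodide, [Na+].[I-]
Why: Conjugate hydroiodination of a terminal ynone: iodide adds to the β-carbon and the allenol is protonated anti to iodine, giving the kinetic (Z)-β-iodoenone, while the isolated vinyl group does not react.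

Step 8
Reactants: 11 (Z)-β-iodoenone with C3 as vinyl
Product: 13 [(4S,5R)-5-formyl-4-[(2Z)-3-iodoprop-2-enoyl]-2,2-dimethyl-1,3-dioxolan-4-yl]methyl benzoate, via secondary ozonide 12 (not isolated)
Conditions: O3, CH2Cl2, −78 °C; then Me2S, −78 °C to rt
Reagents that add atoms: ozone, [O-][O+]=O
Why: Ozonolysis with reductive work-up: the electron-rich monosubstituted alkene reacts far faster with electrophilic ozone than the carbonyl-deactivated iodoalkene, and the neutral work-up leaves the α-alkoxy aldehyde centre at C2 unepimerised.

Step 9
Reactants: 13 [(4S,5R)-5-formyl-4-[(2Z)-3-iodoprop-2-enoyl]-2,2-dimethyl-1,3-dioxolan-4-yl]methyl benzoate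
Product: 15 1,2-O-isopropylidene-3-O-debenzoylzeylenone (cis-fused bicyclic enone; C3 hydroxyl trans to the C2 oxygen), via vinylchromium dichloride 14 (not isolated)
Conditions: CrCl2 (8 equiv), NiCl2 (2 mol%), degassed DMSO, rt, 0.005 M, dark
Reagents that add atoms: none
Why: Nozaki–Hiyama–Kishi coupling: zerovalent nickel, generated from NiCl2 by CrCl2, inserts into the C4–I bond, the vinyl group passes to trivalent chromium with retention of the Z geometry, and vinylchromium 14 adds to the C3 aldehyde. The closest known reaction type is the intramolecular nickel/chromium-mediated coupling of vinyl iodides (β-iodo enones and enoates among them) with aldehydes. The cyclohexenone ring is closed in the 6-exo-trig mode by forming C3–C4, and the Z alkene together with the cis placement of C3 and C6 on the dioxolane keeps the two termini within reach. The new C3 stereocentre is controlled by the C2 stereocentre within the cis-fused bicycle: in the half-chair transition state the C2–O bond lies pseudo-equatorial and anti to the forming C3–C4 bond, C7 is pseudo-equatorial, and the bulky O–Cr group also takes the pseudo-equatorial site on the convex face, so the C3 oxygen ends up trans to the C2 oxygen. The step needs chemoselective metalation of the C–I bond beside a ketone, an aldehyde, a benzoate and a ketal, which the weakly basic, oxophilic organochromium reagent secures, and it needs cyclisation to outrun intermolecular coupling, which high dilution secures.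

Step 10
Reactants: 15 1,2-O-isopropylidene-3-O-debenzoylzeylenone
Product: 16 1,2-O-isopropylidenezeylenone (C3 and C7 benzoates)
Conditions: BzCl, pyridine, DMAP (cat.), CH2Cl2, 0 °C to rt
Reagents that add atoms: benzoyl chloride, O=C(Cl)c1ccccc1
Why: DMAP-catalysed acylation of the secondary allylic alcohol, the only free hydroxyl in the molecule.

Step 11
Reactants: 16 1,2-O-isopropylidenezeylenone
Product: 17 zeylenone (C1 and C2 hydroxyls free)
Conditions: TFA/H2O (9:1), 0 °C
Reagents that add atoms: none
Why: Acid-catalysed hydrolysis of the isopropylidene ketal; the esters and the enone tolerate cold aqueous trifluoroacetic acid, and the short reaction time limits benzoyl migration from O3 to O2.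

Step 12
Reactants: 17 zeylenone
Product: 18 2-O-acetylzeylenone
Conditions: Ac2O, pyridine, CH2Cl2, 0 °C
Reagents that add atoms: acetic anhydride, CC(=O)OC(C)=O
Why: Selective acetylation: the secondary C2 hydroxyl is acylated by Ac2O/pyridine, whereas the tertiary C1 hydroxyl next to the ketone does not react without a stronger acyl-transfer catalyst.

## Compound list

1 | 2,3:5,6-di-O-isopropylidene-α-D-mannofuranose | O[C@H]1O[C@H]([C@H]2COC(C)(C)O2)[C@@H]2OC(C)(C)O[C@H]12 | starting material
2 | formaldehyde | C=O | starting material
3 | 2-C-(hydroxymethyl)-2,3:5,6-di-O-isopropylidene-D-mannofuranose (anomer mixture) | OC1O[C@H]([C@H]2COC(C)(C)O2)[C@@H]2OC(C)(C)O[C@]12CO | intermediate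
4 | ethynylmagnesium bromide | C#C[Mg]Br | starting material
5 | 1-C-ethynyl-2-C-(hydroxymethyl)-2,3:5,6-di-O-isopropylidene-D-mannitol (C6 epimers) | C#CC(O)[C@@]1(CO)OC(C)(C)O[C@H]1[C@H](O)[C@H]1COC(C)(C)O1 | intermediate
6 | 1-C-ethynyl-2-C-(hydroxymethyl)-2,3-O-isopropylidene-D-mannitol (pentol) | C#CC(O)[C@@]1(CO)OC(C)(C)O[C@H]1[C@H](O)[C@H](O)CO | intermediate (not isolated)
7 | ethynyl lactol (C3 hemiacetal closed onto the C6 oxygen, cis-fused to the acetonide, free C7 hydroxymethyl) | C#CC1OC(O)[C@@H]2OC(C)(C)O[C@]12CO | intermediate
8 | enyne diol (vinyl on C2; CH2OH and CH(OH)C≡CH on C1) | C#CC(O)[C@@]1(CO)OC(C)(C)O[C@H]1C=C | intermediate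
9 | C7 monobenzoate of the enyne diol | C#CC(O)[C@@]1(COC(=O)c2ccccc2)OC(C)(C)O[C@H]1C=C | intermediate
10 | ynone (C6 ketone, C7 benzoate, C3 as vinyl) | C#CC(=O)[C@@]1(COC(=O)c2ccccc2)OC(C)(C)O[C@H]1C=C | intermediate
11 | (Z)-β-iodoenone with C3 as vinyl | C=C[C@@H]1OC(C)(C)O[C@]1(COC(=O)c1ccccc1)C(=O)/C=C\I | intermediate
12 | secondary ozonide (1,2,4-trioxolane) of 11 | O1COC(O1)[C@@H]1OC(C)(C)O[C@]1(COC(=O)c1ccccc1)C(=O)/C=C\I | intermediate (not isolated)
13 | [(4S,5R)-5-formyl-4-[(2Z)-3-iodoprop-2-enoyl]-2,2-dimethyl-1,3-dioxolan-4-yl]methyl benzoate | O=C[C@@H]1OC(C)(C)O[C@]1(COC(=O)c1ccccc1)C(=O)/C=C\I | intermediate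
14 | (Z)-vinylchromium dichloride from 13 (trivalent chromium at C4) | O=C[C@@H]1OC(C)(C)O[C@]1(COC(=O)c1ccccc1)C(=O)/C=C\[Cr](Cl)Cl | intermediate (not isolated)
15 | 1,2-O-isopropylidene-3-O-debenzoylzeylenone | CC1(C)O[C@H]2[C@H](O)C=CC(=O)[C@@]2(COC(=O)c3ccccc3)O1 | intermediate
16 | 1,2-O-isopropylidenezeylenone | CC1(C)O[C@H]2[C@H](OC(=O)c3ccccc3)C=CC(=O)[C@@]2(COC(=O)c3ccccc3)O1 | intermediate
17 | zeylenone | O[C@H]1[C@H](OC(=O)c2ccccc2)C=CC(=O)[C@]1(O)COC(=O)c1ccccc1 | intermediate
18 | 2-O-acetylzeylenone | CC(=O)O[C@H]1[C@H](OC(=O)c2ccccc2)C=CC(=O)[C@]1(O)COC(=O)c1ccccc1 | target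

## Step count and risks

Total step count: 12. Longest linear sequence: 12 steps (1 to 18).

Steps most likely to fail:

1. Step 9 (ring closure). The addition to the C3 aldehyde may show poor facial selectivity, so that the epimer with the C3 hydroxyl cis to the C2 oxygen forms in quantity. The fallback sets out from 13: the same closure would be run and the epimeric alcohol 3-epi-15 F1 collected, since it is a separable diastereomer. F1 would then be esterified with inversion at the allylic C3 under Mitsunobu conditions (PhCO2H, PPh3, DIAD, toluene, 0 °C). This gives dibenzoate 16 directly, and the route is rejoined there before step 11.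

2. Step 8 (ozonolysis beside the iodoalkene). Ozone may attack the iodoalkene or oxidise at iodine, or the Z geometry may be lost during the work-up. The fallback sets out from ynone 10 and reverses the order of events. Ozonolysis of 10 (O3, CH2Cl2, −78 °C; then Me2S) would pass through the ozonide of the ynone F2 to the ynone aldehyde F3. Hydroiodination of F3 (NaI, AcOH, rt, dark) would then give 13, where the route is rejoined.

3. Step 2 (Grignard addition to the unprotected branched lactol). The magnesium dialkoxide may lose formaldehyde by retro-aldol cleavage, or addition to the hindered aldehyde may stall. The fallback sets out from 3. Selective silylation of the primary hydroxyl (TBSCl, imidazole, DMF, 0 °C) would give the 7-O-silyl lactol F4. Addition of HC≡CMgBr (3 equiv, THF, 0 °C to rt) would give the silylated propargylic diol F5; a silyl shift to the C6 oxygen would be harmless. Desilylation (tetrabutylammonium fluoride, THF, 0 °C) would return triol 5, where the route is rejoined.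

Further compounds
F1 | step 9 | 3-epi-15 (C3 hydroxyl cis to the C2 oxygen) | CC1(C)O[C@H]2[C@@H](O)C=CC(=O)[C@@]2(COC(=O)c3ccccc3)O1
F2 | step 8 | secondary ozonide of ynone 10 | C#CC(=O)[C@@]1(COC(=O)c2ccccc2)OC(C)(C)O[C@H]1C1OCOO1
F3 | step 8 | ynone aldehyde (C3 formyl, C6 ethynyl ketone, C7 benzoate) | C#CC(=O)[C@@]1(COC(=O)c2ccccc2)OC(C)(C)O[C@H]1C=O
F4 | step 2 | 7-O-(tert-butyldimethylsilyl) derivative of lactol 3 | OC1O[C@H]([C@H]2COC(C)(C)O2)[C@@H]2OC(C)(C)O[C@]12CO[Si](C)(C)C(C)(C)C
F5 | step 2 | 7-O-(tert-butyldimethylsilyl) derivative of triol 5 | C#CC(O)[C@@]1(CO[Si](C)(C)C(C)(C)C)OC(C)(C)O[C@H]1[C@H](O)[C@H]1COC(C)(C)O1
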